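Start from amounts and count what is left. Each first product holds one partner, each double product two, each triple product 3.

| flask | substrate | partner | remark | time |
|---|---|---|---|---|
| noon | 2 mM | 0.40 equiv (fed, over 3.0 s) | run made earlier |  |
| spring | 2 mM | 1.6 equiv (fed, over 3.0 s) | run made earlier |  |
| dusk | 4 mM | 0.80 equiv (fed, over 3.0 s) | run made earlier |  |
| flask | 2.0 mM | 0.800 equiv (fed, over 3.0 s) |  | 6.0 min |

| run | time / min | substrate / % | first product / % | double product / % |
|---|---|---|---|---|
| noon | 0.500 | 51 | 21 | 2 |
| noon | 0.833 | 48 | 25 | 5 |
| noon | 1.33 | 44 | 29 | 2 |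
| noon | 2.00 | 39 | 30 | 2 |
| noon | 3.00 | 40 | 30 | 0 |
| noon | 5.00 | 41 | 30 | 1 |
| noon | 8.00 | 40 | 33 | 4 |
| spring | 1.00 | 13 | 46 | 30 |
| spring | 2.00 | 5 | 38 | 36 |
| spring | 3.00 | 3 | 34 | 44 |
| spring | 4.00 | 2 | 34 | 43 |
| spring | 5.00 | 2 | 29 | 46 |
| spring | 6.00 | 1 | 32 | 44 |
| spring | 8.00 | 2 | 29 | 46 |
| dusk | 0.500 | 27 | 41 | 9 |
| dusk | 1.00 | 23 | 45 | 12 |
| dusk | 2.00 | 23 | 44 | 8 |
| dusk | 4.00 | 20 | 45 | 5 |
| dusk | 8.00 | 15 | 46 | 1 |

(each reading ± 1.5 percentage points)



- substrate at 6.0 min, in percent of the substrate charged
- first product at 6.0 min, in percent of the substrate charged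
- double product at 6.0 min, in percent of the substrate charged
- triple product at 6.0 min, in percent of the substrate charged

Take two amounts. The room is the partner charge minus the partner held in first and double product, in percent of the substrate charged. The gap is the substrate not read as substrate, first or double product. The dusk readings at 8.00 min give a gap of 38.0% and a room of 32.0%. Their ratio, room over gap, is the gap loading 0.842, a reading with the scatter of its parts. At dusk, a gap made of triple product needs 114% of partner, more than the room.

The flask has the equivalents of dusk, so my reckoning carries that room over as an estimate, gives all of it to triple product and arrives at about 10.7% triple product as an upper estimate. The forecast gives 21% substrate, 44% first product, 7% double product and 28% triple product: “I take the gap as triple product”. My estimate stands lower than its triple product.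

The flask gives 18.6% substrate, 45.0% first product, 7.60% double product and 0.468% triple product.

    substrate + partner → first product (k = 23.2 M⁻¹ s⁻¹)
    partner + first product → double product (k = 8.50 M⁻¹ s⁻¹)
    partner + double product → triple product (k = 1.52 M⁻¹ s⁻¹)
    partner + triple product → tetra adduct (k = 8.11 M⁻¹ s⁻¹)
    substrate + double product → side product (k = 6.02 M⁻¹ s⁻¹)
    substrate ⇌ dormant form (K = 0.551, k = 0.0664 s⁻¹)

Partner, the limiting reagent, is down to 0.10% of its own charge at 6.00 min, and the gap loading of the flask is 0.687. With substrate as charged, double product has a half-life of 0.96 min by loss to side product, shorter than 6.0 min. At 6.00 min the flask holds 18.0% side product, a percentage in which each side product counts as two, against 0.468% triple product. The neighbour with 0.200 equiv of partner holds 28.5% dormant form at 6.00 min and has a gap loading of 0.0623.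

The earlier runs and the new flask are simulated with made-up constants; the scatter is artificial.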